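The route rests on cutting two neighbouring bonds of the hexasubstituted benzene ring: the bond from one ring carbon to the carbonyl carbon of the (S)-2-methylbutanoyl group and the bond from the adjacent ring carbon to its phenolic oxygen. This ortho-hydroxyaryl ketone motif is the feature exploited: an aryne inserts into the C–O bond of free (S)-2-methylbutanoic acid, so one operation delivers acyl carbon and oxygen with the stereocentre untouched. The aryne precursor is an ortho-trimethylsilyl aryl triflate bearing two MOM ethers and the prenyl group, made from phloroglucinol by two carbamate-directed metalations in one flask. MOM removal and a methylene bridge to a separately made 4-hydroxy-2-pyrone ring finish the target.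

Key step: step 5

Remarks on the chemistry (one line each):
- Structures: triflate 10, acid 11 and ketone 13 map onto the target, with acyl and prenyl each between two ring oxygens and the one unsubstituted ring carbon left for the bridge; the (S) descriptor is the same in 11, 13, 14 and 21 because the centre is never touched and the priority order carbonyl carbon > ethyl > methyl > H holds throughout.
- Precursor assembly: silicon and prenyl are placed by carbamate-directed metalation (silicon first, prenyl second, one N-silyl protection serving both) and not by C-alkylation of a phenoxide, because the carbamate fixes both positions and is later removed by mild base in the flask in which the triflate is made.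
- Convention: lithiated, cuprated and enolate species are treated as transient and are described in the Why lines; only discrete neutral in-flask compounds are numbered.

Step 1
Reactants: 1 phloroglucinol
Product: 2 3,5-bis(methoxymethoxy)phenol
Conditions: MOMCl (2.0 equiv), iPr2NEt (2.5 equiv), CH2Cl2/DMF, 0 °C to rt
Reagents that add atoms: chloromethyl methyl ether (MOMCl), COCCl
Why: Base-mediated O-alkylation of the phenol with the chloromethyl ether (Williamson-type MOM protection) should give the bis-ether as the major component of a statistical mixture when two equivalents are used, and it is separated by chromatography from the mono- and tris-ethers.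

Step 2
Reactants: 2 3,5-bis(methoxymethoxy)phenol
Product: 3 3,5-bis(methoxymethoxy)phenyl N-isopropylcarbamate
Conditions: iPrNCO (1.3 equiv), Et3N (0.2 equiv), CH2Cl2, rt
Reagents that add atoms: isopropyl isocyanate, CC(C)N=C=O
Why: Amine-catalysed addition of the free phenol to the isocyanate (carbamoylation) should give the secondary carbamate, chosen because it is the strongest ortho-director on the ring and can later be removed by mild base without touching silicon, MOM or prenyl groups.

Step 3
Reactants: 3 3,5-bis(methoxymethoxy)phenyl N-isopropylcarbamate; 4 prenyl bromide (1-bromo-3-methylbut-2-ene)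
Product: 8 3,5-bis(methoxymethoxy)-2-(3-methylbut-2-enyl)-6-(trimethylsilyl)phenyl N-isopropylcarbamate, via N-silyl carbamate 5 (not isolated), via N-silyl C-silyl carbamate 6 (not isolated), via N-silyl prenyl carbamate 7 (not isolated)
Conditions: TBSOTf (1.05 equiv), TMEDA, Et2O, 0 °C to rt; n-BuLi, TMEDA, −78 °C; TMSCl (1.0 equiv), −78 to −20 °C; n-BuLi, TMEDA, −78 °C; CuBr·SMe2 (1.1 equiv), −78 to −40 °C; 4, −78 to 0 °C; aq. NH4Cl, then 10% aq. citric acid
Reagents that add atoms: chlorotrimethylsilane (TMSCl), C[Si](C)(C)Cl
Why: Two consecutive carbamate-directed ortho-metalations run under a single in-flask N-silyl protection (one equivalent of TBSOTf gives 5 without activating the MOM acetals), in which n-BuLi/TMEDA first removes one of the two equivalent protons between the carbamate and a MOM ether and TMSCl traps the aryllithium as 6, a second n-BuLi/TMEDA deprotonation takes the only remaining proton beside the carbamate, lithium-to-copper transmetalation and SN2 allylic substitution of 4 at its primary carbon give the linear prenyl compound 7, and the N–Si bond is hydrolysed on the mild acidic work-up.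

Step 4
Reactants: 8 3,5-bis(methoxymethoxy)-2-(3-methylbut-2-enyl)-6-(trimethylsilyl)phenyl N-isopropylcarbamate
Product: 10 3,5-bis(methoxymethoxy)-6-(3-methylbut-2-enyl)-2-(trimethylsilyl)phenyl trifluoromethanesulfonate, via silyl phenol 9 (not isolated)
Conditions: DBU (1.5 equiv), Et2NH (1.2 equiv), MeCN, 40 °C; then PhNTf2 (1.5 equiv), rt to 40 °C
Reagents that add atoms: N-phenylbis(trifluoromethanesulfonimide) (PhNTf2), O=S(=O)(N(c1ccccc1)S(=O)(=O)C(F)(F)F)C(F)(F)F
Why: DBU deprotonates the carbamate N–H and the anion loses isopropyl isocyanate by an E1cB pathway that needs no attack at the crowded carbonyl (Et2NH scavenges the isocyanate as a urea), and the phenoxide of 9 is then O-sulfonylated by PhNTf2 in the same flask.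

Step 5
Reactants: 10 3,5-bis(methoxymethoxy)-6-(3-methylbut-2-enyl)-2-(trimethylsilyl)phenyl trifluoromethanesulfonate; 11 (S)-2-methylbutanoic acid
Product: 13 (S)-1-[2-hydroxy-4,6-bis(methoxymethoxy)-3-(3-methylbut-2-enyl)phenyl]-2-methylbutan-1-one, via aryne 12 (not isolated)
Conditions: CsF (4 equiv), 11 (1.2 equiv), THF, 125 °C, sealed tube
Reagents that add atoms: none
Why: Fluoride removes the trimethylsilyl group of 10 and the resulting aryl anion expels triflate to give aryne 12; cesium (S)-2-methylbutanoate then adds through oxygen to the aryne carbon next to the prenyl group, and the aryl anion so formed next to the MOM ether attacks the ester carbonyl in an intramolecular acyl transfer through a four-membered alkoxide that opens to the chelated phenoxide of 13. The closest known reaction type is the fluoride-induced insertion of arynes into the C–O bond of carboxylic acids (an aryne sigma-bond insertion, formally O-arylation followed by an anionic Fries-type 1,3-acyl shift), which gives ortho-hydroxyaryl ketones from aliphatic and aromatic acids and is regioselective with 3-alkoxy arynes. No ring is retained, because the four-membered intermediate only mediates the acyl shift, and no stereocentre is created; the (S) centre of 11 lies alpha to the migrating carbonyl, takes no part in bond making, and should resist enolisation because the product is held as a chelated phenoxide whose ketone is twisted between two ortho substituents. Two selectivities are needed: regioselective O-addition, secured by the C–O bond of the MOM ether, which polarises the aryne and stabilises the developing carbanion on the adjacent carbon so that the nucleophile enters at the distal carbon despite the neighbouring prenyl CH2, and acyl transfer in preference to protonation of the aryl anion, secured by aprotic THF at high temperature, only a small excess of acid and excess CsF that binds the released proton as bifluoride. The slow dissolution of CsF in THF keeps the aryne concentration low, which should suppress ene reaction of 12 with the prenyl alkene of a second molecule.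

Step 6
Reactants: 13 (S)-1-[2-hydroxy-4,6-bis(methoxymethoxy)-3-(3-methylbut-2-enyl)phenyl]-2-methylbutan-1-one
Product: 14 (S)-2-methyl-1-[2,4,6-trihydroxy-3-(3-methylbut-2-enyl)phenyl]butan-1-one
Conditions: HCl (3 M aq.), MeOH, rt
Reagents that add atoms: none
Why: Acid-catalysed acetal exchange with methanol (MOM cleavage) should free both phenols at room temperature, where protonation of the prenyl alkene (chroman formation) and enolisation of the hydrogen-bonded ketone (loss of the stereocentre) are not expected to compete.

Step 7
Reactants: 15 methyl 3-oxopentanoate; 16 N-methoxy-N-methylpropanamide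
Product: 17 methyl 4-methyl-3,5-dioxoheptanoate
Conditions: NaH, THF, 0 °C; n-BuLi, 0 °C; 16, 0 °C to rt; aq. HCl
Reagents that add atoms: none
Why: Crossed Claisen-type acylation of the β-keto ester dianion at its more nucleophilic terminal carbon, where the chelated tetrahedral adduct of the N-methoxy-N-methyl amide survives until the acidic quench so that neither over-addition nor proton transfer from the product interferes; the new methyl-bearing carbon is formed without control and becomes sp2 in step 8.

Step 8
Reactants: 17 methyl 4-methyl-3,5-dioxoheptanoate
Product: 18 6-ethyl-4-hydroxy-5-methyl-2H-pyran-2-one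
Conditions: DBU, toluene, reflux; aq. HCl work-up
Reagents that add atoms: none
Why: DBU enolises the 3,5-diketo ester and the C5 enolate oxygen attacks the methyl ester in a 6-exo-trig lactonisation (intramolecular transesterification) with loss of methanol, after which tautomerisation gives the 4-hydroxy-2-pyrone.

Step 9
Reactants: 14 (S)-2-methyl-1-[2,4,6-trihydroxy-3-(3-methylbut-2-enyl)phenyl]butan-1-one; 18 6-ethyl-4-hydroxy-5-methyl-2H-pyran-2-one
Product: 21 (S)-6-ethyl-4-hydroxy-5-methyl-3-{[2,4,6-trihydroxy-3-(2-methylbutanoyl)-5-(3-methylbut-2-enyl)phenyl]methyl}-2H-pyran-2-one, via pyrone Mannich base 19 (not isolated), via methylidene pyrandione 20 (not isolated)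
Conditions: 18, [Me2N=CH2]I (1.1 equiv), MeCN, rt; then 14, 50 °C
Reagents that add atoms: dimethylmethylideneammonium iodide, C=[N+](C)C.[I-]
Why: Mannich reaction of the pyrone at C3 gives 19, which on warming loses dimethylamine to the methylidene pyrandione 20, and this Michael acceptor is captured by the single unsubstituted ring carbon of acylphloroglucinol 14 in a Friedel–Crafts-type conjugate addition, a three-component methylene bridging known for 4-hydroxy-2-pyrones and prenylated acylphloroglucinols.

Compound list
1 | phloroglucinol (benzene-1,3,5-triol) | Oc1cc(O)cc(O)c1 | starting material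
2 | 3,5-bis(methoxymethoxy)phenol | COCOc1cc(O)cc(OCOC)c1 | intermediate
3 | 3,5-bis(methoxymethoxy)phenyl N-isopropylcarbamate | CC(C)NC(=O)Oc1cc(OCOC)cc(OCOC)c1 | intermediate
4 | prenyl bromide (1-bromo-3-methylbut-2-ene) | CC(C)=CCBr | starting material
5 | 3,5-bis(methoxymethoxy)phenyl N-(tert-butyldimethylsilyl)-N-isopropylcarbamate | CC(C)N([Si](C)(C)C(C)(C)C)C(=O)Oc1cc(OCOC)cc(OCOC)c1 | intermediate (not isolated)
6 | 3,5-bis(methoxymethoxy)-2-(trimethylsilyl)phenyl N-(tert-butyldimethylsilyl)-N-isopropylcarbamate | CC(C)N([Si](C)(C)C(C)(C)C)C(=O)Oc1cc(OCOC)cc(OCOC)c1[Si](C)(C)C | intermediate (not isolated)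
7 | 3,5-bis(methoxymethoxy)-2-(3-methylbut-2-enyl)-6-(trimethylsilyl)phenyl N-(tert-butyldimethylsilyl)-N-isopropylcarbamate | CC(C)N([Si](C)(C)C(C)(C)C)C(=O)Oc1c(CC=C(C)C)c(OCOC)cc(OCOC)c1[Si](C)(C)C | intermediate (not isolated)
8 | 3,5-bis(methoxymethoxy)-2-(3-methylbut-2-enyl)-6-(trimethylsilyl)phenyl N-isopropylcarbamate | CC(C)NC(=O)Oc1c(CC=C(C)C)c(OCOC)cc(OCOC)c1[Si](C)(C)C | intermediate
9 | 3,5-bis(methoxymethoxy)-2-(3-methylbut-2-enyl)-6-(trimethylsilyl)phenol | COCOc1cc(OCOC)c([Si](C)(C)C)c(O)c1CC=C(C)C | intermediate (not isolated)
10 | 3,5-bis(methoxymethoxy)-6-(3-methylbut-2-enyl)-2-(trimethylsilyl)phenyl trifluoromethanesulfonate | COCOc1cc(OCOC)c([Si](C)(C)C)c(OS(=O)(=O)C(F)(F)F)c1CC=C(C)C | intermediate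
11 | (S)-2-methylbutanoic acid | CC[C@H](C)C(=O)O | starting material
12 | 4,6-bis(methoxymethoxy)-3-(3-methylbut-2-enyl)-1,2-didehydrobenzene (aryne) | COCOC1=C(CC=C(C)C)C#CC(OCOC)=C1 | intermediate (not isolated)
13 | (S)-1-[2-hydroxy-4,6-bis(methoxymethoxy)-3-(3-methylbut-2-enyl)phenyl]-2-methylbutan-1-one | COCOc1cc(OCOC)c(C(=O)[C@@H](C)CC)c(O)c1CC=C(C)C | intermediate
14 | (S)-2-methyl-1-[2,4,6-trihydroxy-3-(3-methylbut-2-enyl)phenyl]butan-1-one | Oc1cc(O)c(C(=O)[C@@H](C)CC)c(O)c1CC=C(C)C | intermediate
15 | methyl 3-oxopentanoate | CCC(=O)CC(=O)OC | starting material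
16 | N-methoxy-N-methylpropanamide | CCC(=O)N(C)OC | starting material
17 | methyl 4-methyl-3,5-dioxoheptanoate (racemic at C4, enolisable) | CCC(=O)C(C)C(=O)CC(=O)OC | intermediate
18 | 6-ethyl-4-hydroxy-5-methyl-2H-pyran-2-one | CCc1oc(=O)cc(O)c1C | intermediate
19 | 3-[(dimethylamino)methyl]-6-ethyl-4-hydroxy-5-methyl-2H-pyran-2-one | CCc1oc(=O)c(CN(C)C)c(O)c1C | intermediate (not isolated)
20 | 6-ethyl-5-methyl-3-methylidene-2H-pyran-2,4(3H)-dione | CCC1=C(C)C(=O)C(=C)C(=O)O1 | intermediate (not isolated)
21 | (S)-6-ethyl-4-hydroxy-5-methyl-3-{[2,4,6-trihydroxy-3-(2-methylbutanoyl)-5-(3-methylbut-2-enyl)phenyl]methyl}-2H-pyran-2-one (CNP0209307.1) | CCc1oc(=O)c(Cc2c(O)c(CC=C(C)C)c(O)c(C(=O)[C@@H](C)CC)c2O)c(O)c1C | target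

Total step count: 9. Longest linear sequence: 7 steps (steps 1 to 6 and step 9, from phloroglucinol); the pyrone branch is steps 7 and 8.

Steps most likely to fail

Step 5 (key step). Three processes may go wrong: protonation of the aryl anion before the acyl shift, which stops the sequence at plain O-arylation; addition of the carboxylate at the wrong aryne carbon, because the favoured one is shielded by the prenyl CH2; and base-induced epimerisation alpha to the ketone at 125 °C, to be checked on 13 by chiral HPLC against material made from racemic acid. The fallback replaces aryne insertion by electrophilic acylation of the intact ring; it sets out from phloroglucinol 1 and acid 11 and comes back to the route at 14. Acid 11 is converted with oxalyl chloride and catalytic DMF in CH2Cl2 into (S)-2-methylbutanoyl chloride F1, which acylates 1 under Friedel–Crafts conditions (AlCl3, nitrobenzene/CH2Cl2, rt to 50 °C) to give (S)-2-methyl-1-(2,4,6-trihydroxyphenyl)butan-1-one F2. Mono-C-prenylation of F2 with prenyl bromide 4 (DBU, THF, rt) and chromatographic removal of over-alkylated material should give 14, which enters step 9.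

Step 3. Four processes may go wrong: incomplete silylation before the second base charge, so that prenyl enters at the position meant for silicon; metalation at the ring position between the two MOM ethers instead of beside the carbamate; migration of the carbamoyl group to carbon on warming (anionic Fries shift); and allylic substitution at the tertiary end of the prenyl unit. The fallback replaces the double metalation by C-alkylation of a phenoxide followed by a single metalation; it sets out from phenol 2 and comes back to the route at 8. The phenoxide of 2 (NaH, toluene, 0 °C to rt) is alkylated on the carbon ortho to oxygen by prenyl bromide 4 to give 3,5-bis(methoxymethoxy)-2-(3-methylbut-2-enyl)phenol F3, separated from O-alkylated and para-alkylated isomers. Treatment with iPrNCO/Et3N gives 3,5-bis(methoxymethoxy)-2-(3-methylbut-2-enyl)phenyl N-isopropylcarbamate F4. In-flask N-silylation (TBSOTf, TMEDA) gives 3,5-bis(methoxymethoxy)-2-(3-methylbut-2-enyl)phenyl N-(tert-butyldimethylsilyl)-N-isopropylcarbamate F5. Metalation with n-BuLi/TMEDA at −78 °C at the one free ring position beside the carbamate and trapping with TMSCl should give 7, which is hydrolysed on work-up to 8.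

Step 9. Two processes may go wrong: self-coupling of either partner through the methylidene intermediate to symmetrical methylene-bridged dimers, and slow capture by the hindered arene. The fallback places the electrophilic carbon on the arene instead of the pyrone; it sets out from 14 and comes back to the route at 21. Compound 14 is aminomethylated at its free ring carbon with dimethylmethylideneammonium iodide (CH2Cl2, rt, NaHCO3 work-up) to the isolable Mannich base (S)-1-[3-[(dimethylamino)methyl]-2,4,6-trihydroxy-5-(3-methylbut-2-enyl)phenyl]-2-methylbutan-1-one F6. Heating F6 with pyrone 18 in dioxane (90 °C) should expel dimethylamine to give the ortho-quinone methide (S)-3,5-dihydroxy-6-methylidene-4-(2-methylbutanoyl)-2-(3-methylbut-2-enyl)cyclohexa-2,4-dien-1-one F7, which is trapped by C3 of 18 in a Michael addition to give 21.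

Further compounds
F1 | step 5 | (S)-2-methylbutanoyl chloride | CC[C@H](C)C(=O)Cl
F2 | step 5 | (S)-2-methyl-1-(2,4,6-trihydroxyphenyl)butan-1-one | CC[C@H](C)C(=O)c1c(O)cc(O)cc1O
F3 | step 3 | 3,5-bis(methoxymethoxy)-2-(3-methylbut-2-enyl)phenol | COCOc1cc(O)c(CC=C(C)C)c(OCOC)c1
F4 | step 3 | 3,5-bis(methoxymethoxy)-2-(3-methylbut-2-enyl)phenyl N-isopropylcarbamate | CC(C)NC(=O)Oc1cc(OCOC)cc(OCOC)c1CC=C(C)C
F5 | step 3 | 3,5-bis(methoxymethoxy)-2-(3-methylbut-2-enyl)phenyl N-(tert-butyldimethylsilyl)-N-isopropylcarbamate | CC(C)N([Si](C)(C)C(C)(C)C)C(=O)Oc1cc(OCOC)cc(OCOC)c1CC=C(C)C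
F6 | step 9 | (S)-1-[3-[(dimethylamino)methyl]-2,4,6-trihydroxy-5-(3-methylbut-2-enyl)phenyl]-2-methylbutan-1-one | CC[C@H](C)C(=O)c1c(O)c(CN(C)C)c(O)c(CC=C(C)C)c1O
F7 | step 9 | (S)-3,5-dihydroxy-6-methylidene-4-(2-methylbutanoyl)-2-(3-methylbut-2-enyl)cyclohexa-2,4-dien-1-one | C=C1C(=O)C(CC=C(C)C)=C(O)C(C(=O)[C@@H](C)CC)=C1O
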